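The ratio of left-handed to right-handed product falls towards one in the earlier runs, so a late reading does not give the excess asked for at the early time.

| flask | left-handed substrate | right-handed substrate | solid reagent | remark | time |
|---|---|---|---|---|---|
| north-east | 0.050 M | 0.050 M | 2 equiv | run made earlier |  |
| north-west | 0.050 M | 0.050 M | 8 equiv | run made earlier |  |
| north | 0.10 M | 0.10 M | 4 equiv | run made earlier |  |
| flask | 0.050 M | 0.050 M | 4.00 equiv |  | 40 h |

| run | time / h | left-handed product / % | right-handed product / % | left-handed substrate / % |
|---|---|---|---|---|
| north-east | 4.00 | 0 | 0.2 | 37.6 |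
| north-east | 6.00 | 1.8 | 0.6 | 36.1 |
| north-east | 10.0 | 1.4 | 0.9 | 34.4 |
| north-east | 20.0 | 4.9 | 3.4 | 31.2 |
| north-east | 30.0 | 8.6 | 6.9 | 28.3 |
| north-east | 50.0 | 14.1 | 12.5 | 20.6 |
| north-west | 3.00 | 0.7 | 0 | 37.8 |
| north-west | 10.0 | 1.9 | 1.8 | 34.8 |
| north-west | 15.0 | 4.2 | 2.3 | 34.3 |
| north-west | 25.0 | 7.8 | 5.6 | 29.6 |
| north-west | 40.0 | 11.4 | 10.1 | 25.2 |
| north-west | 50.0 | 13.6 | 12.9 | 21.8 |
| north | 4.00 | 0.1 | 0.5 | 36.6 |
| north | 12.0 | 2.6 | 1.5 | 34.6 |
| north | 20.0 | 5.5 | 3.8 | 32.1 |
| north | 30.0 | 7.9 | 6.4 | 28.6 |
| north | 50.0 | 13.0 | 10.2 | 23.1 |

(each reading ± 0.5 percentage points)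

- excess of left-handed product over right-handed product in the product at 50 min
- excess of left-handed product over right-handed product in the product at 40 h
- part of the left-handed substrate and right-handed substrate charged together that has reacted at 40 h

- partner is single-handed; left-handed substrate and right-handed substrate are mirror images of each other, charged as a racemate, each of them at the stated concentration
- given per volume of solution although it is solid: solid reagent
- at the start none of the solid reagent is in solution
- what has gone into achiral form counts as reacted
- an excess is the difference of the two amounts in percent of their sum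
- an excess is below zero if the other one leads
- the handed part of partner does not stay in what it makes, so the products of the two hands are mirror images too

But the late readings give something else. In the 6 readings from 30.0 h on, left-handed product leads right-handed product by 1.6 percentage points on average, with no trend beyond the scatter. Meanwhile the two products together gain 10 points in 20.0 h, on the mean of the north-east and north runs.

So, within the scatter, the lead is being lost as fast as it is made. Call that lead divided by the hourly gain the lead time, 3.20 h, a reading: the time a lead survives if new product is purely left-handed.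

The readings show a lag, so in your reckoning making climbs steadily from zero, and the average product present at the early time has existed for a third of 50 min. Against the lead time, that costs 8.68% of a full excess, giving 91.3%. That figure assumes purely left-handed new product. Put it back in as the excess of new product, which lengthens the lead time by the same ratio, go round once more, and you commit to 84.1%.

The forecast gives 30% for the excess at 50 min, well below your figure, then 7% for the excess at 40 h and 47% reacted at 40 h, saying of the early figure “though this is uncertain”.

The flask gives 80.6%, 8.34% and 50.5%, in the same order.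

    partner + left-handed substrate → left-handed product (k = 2.26 × 10⁻⁴ L mol⁻¹ s⁻¹)
    partner + right-handed substrate → right-handed product (k = 1.57 × 10⁻⁵ L mol⁻¹ s⁻¹)
    left-handed substrate ⇌ achiral form (K = 0.620, k = 5.67 × 10⁻⁴ s⁻¹)
    right-handed substrate ⇌ achiral form (K = 0.620, k = 5.67 × 10⁻⁴ s⁻¹)
    achiral form → waste (k = 4.92 × 10⁻⁶ s⁻¹)
    left-handed product ⇌ right-handed product (k = 3.83 × 10⁻⁵ s⁻¹)
    2 partner → homo dimer (k = 1.28 × 10⁻⁴ L mol⁻¹ s⁻¹)
    solid reagent ⇌ partner, rate k8*(cs8 - [partner]) while solid is left; crystals form when [partner] > cs8 (solubility = 43.0 mM, k = 1.93 × 10⁻⁵ s⁻¹)

Left-handed product passes to right-handed product (racemisation) with a forward half-life of 5.0 h, short against 40 h. Multiply the lead time by this flask's hourly gain of product between 20.0 h and 40.0 h, divide by its 21.4% of product, and you get an excess of 8.93% at 40.0 h. The neighbour flask with 10.0 equiv of solid reagent holds the same 0.0255 M of partner and stands at 8.34%.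

The data are simulated with made-up constants; noise was put on by code.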